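**Retrosynthetic overview**
1. The C2-symmetric tetraene 30 is cut at the central C(sp2)–C(sp2) bond: Pd homocoupling of (E)-dienyl iodide 28, which comes from enal 27 by Takai olefination.
2. The cyclohexene (last ring formed) comes from ring-closing metathesis of diene-diol 25, made from terminal oxirane 22 and the dianion of methallyl alcohol 23.
3. The quaternary C–C bond and both ring stereocentres come from a glycolate Ireland–Claisen [3,3] rearrangement of ester 14; the chirality is relayed from (S)-but-3-yn-2-ol 6 and the relay carbon later leaves as propene.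
4. Z-allylic alcohol 10 comes from alkynol 8 by syn-carbomagnesiation; 8 comes from 6 and epoxy iodide 5.
5. The dimethyloxirane (first ring formed) comes from (S)-α-hydroxy-γ-butyrolactone 1. Ring order: dimethyloxirane, then a transient terminal oxirane, then the cyclohexene.

Assumption: 1, 6, 11 and 23 are taken as catalogue compounds; species marked "not isolated" are drawn in their simplest covalent form.

**Route**

Step 1
Reactants: 1 (S)-3-hydroxyoxolan-2-one
Product: 2 (S)-2-oxooxolan-3-yl methanesulfonate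
Conditions: MsCl, Et3N, CH2Cl2, −20 → 0 °C
Reagents that add atoms: methanesulfonyl chloride CS(=O)(=O)Cl
Why: O-sulfonylation turns the bought (S)-carbinol into a leaving group without breaking its C–O bond, so the configuration is retained.

Step 2
Reactants: 2 (S)-2-oxooxolan-3-yl methanesulfonate
Product: 4 2-[(2R)-3,3-dimethyloxiran-2-yl]ethan-1-ol, via diol mesylate 3 (not isolated)
Conditions: MeMgBr (2.3 equiv), THF, −78 → −20 °C; then MeOH, K2CO3, 0 °C → rt
Reagents that add atoms: methylmagnesium bromide C[Mg]Br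
Why: Double Grignard addition to the lactone carbonyl gives a tertiary alkoxide next to the mesylate, and intramolecular Williamson (SN2) closure inverts that carbon, so the bought (S)-centre becomes the (R)-oxirane carbon while the lactone ring oxygen is released as the primary alcohol.

Step 3
Reactants: 4 2-[(2R)-3,3-dimethyloxiran-2-yl]ethan-1-ol
Product: 5 (3R)-3-(2-iodoethyl)-2,2-dimethyloxirane
Conditions: I2, PPh3, imidazole, CH2Cl2, 0 °C
Reagents that add atoms: iodine II
Why: Appel-type iodination of the primary alcohol under imidazole buffering leaves the oxirane closed and touches no stereocentre.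

Step 4
Reactants: 6 (2S)-but-3-yn-2-ol; 5 (3R)-3-(2-iodoethyl)-2,2-dimethyloxirane
Product: 8 (2S)-6-[(2R)-3,3-dimethyloxiran-2-yl]hex-3-yn-2-ol, via dilithio alkynolate 7 (not isolated)
Conditions: n-BuLi (2.1 equiv), THF, −78 → −20 °C; then 5, DMPU, −20 °C → rt
Reagents that add atoms: none
Why: SN2 alkylation of the C,O-dianion occurs at the acetylide carbon with the primary iodide, the hindered trisubstituted oxirane being far less reactive, and both stereocentres are carried over unchanged.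

Step 5
Reactants: 8 (2S)-6-[(2R)-3,3-dimethyloxiran-2-yl]hex-3-yn-2-ol
Product: 10 (2S,3Z)-6-[(2R)-3,3-dimethyloxiran-2-yl]-4-methylhex-3-en-2-ol, via alkenylmagnesium alkoxide 9 (not isolated)
Conditions: MeMgBr (5 equiv), Fe(acac)3 (15 mol %), THF, −78 → 0 °C; then pH 7 buffer
Reagents that add atoms: methylmagnesium bromide C[Mg]Br
Why: Alkoxide-directed, iron-catalysed syn-carbomagnesiation puts methyl on the distal alkyne carbon and magnesium on the proximal one, so after protonation the methyl is trans and the epoxyethyl chain cis to the carbinol carbon (Z olefin).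

Step 6
Reactants: 10 (2S,3Z)-6-[(2R)-3,3-dimethyloxiran-2-yl]-4-methylhex-3-en-2-ol; 11 trimethylsilyl 2-[(trimethylsilyl)oxy]acetate
Product: 14 (2S,3Z)-6-[(2R)-3,3-dimethyloxiran-2-yl]-4-methylhex-3-en-2-yl 2-hydroxyacetate, via 2-[(trimethylsilyl)oxy]acetyl chloride 12 (not isolated), via silyl ether ester 13 (not isolated)
Conditions: 11, (COCl)2, cat. DMF, CH2Cl2, 0 °C → rt, volatiles removed; then 10, pyridine, cat. DMAP, CH2Cl2, 0 °C; then MeOH, cat. K2CO3, 0 °C, 10 min
Reagents that add atoms: none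
Why: Acylation of the secondary alcohol by the acid chloride made in the flask, then methanolysis of the labile primary trimethylsilyl ether, gives the free glycolate ester with retention at the carbinol.

Step 7
Reactants: 14 (2S,3Z)-6-[(2R)-3,3-dimethyloxiran-2-yl]-4-methylhex-3-en-2-yl 2-hydroxyacetate
Product: 19 methyl (2S,3S,4E)-3-[2-[(2R)-3,3-dimethyloxiran-2-yl]ethyl]-2-hydroxy-3-methylhex-4-enoate, via lithium enediolate 15 (not isolated), via bis-silyl ketene acetal 16 (not isolated), via silyl ester 17 (not isolated), via hydroxy acid 18 (not isolated)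
Conditions: LiN(i-Pr)2 (2.5 equiv), THF, −78 °C; Me3SiCl (3 equiv), −78 °C → rt, then 45 °C; pH 5 buffer; Me3SiCHN2, MeOH/toluene, 0 °C
Reagents that add atoms: (trimethylsilyl)diazomethane C[Si](C)(C)C=[N+]=[N-]
Why: The Ireland–Claisen [3,3]-sigmatropic rearrangement of the O,O-cis enediolate-derived ketene acetal goes through a chair with the carbinol methyl equatorial, so the bought (S)-carbinol chirality is transferred across the Z olefin, forming the quaternary C–C bond and setting the quaternary carbon and the adjacent carbinol together (hydroxyl on the same side as the epoxyethyl arm), and the acid is methylated at once so the oxirane never sits beside a free acid.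

Step 8
Reactants: 19 methyl (2S,3S,4E)-3-[2-[(2R)-3,3-dimethyloxiran-2-yl]ethyl]-2-hydroxy-3-methylhex-4-enoate
Product: 20 (2S,3S,4E)-3-[2-[(2R)-3,3-dimethyloxiran-2-yl]ethyl]-3-methylhex-4-ene-1,2-diol
Conditions: LiBH4, THF/MeOH, 0 °C → rt
Reagents that add atoms: none
Why: Chemoselective borohydride reduction of the α-hydroxy ester, assisted by the neighbouring alkoxide, gives the 1,2-diol without touching oxirane, olefin or any stereocentre.

Step 9
Reactants: 20 (2S,3S,4E)-3-[2-[(2R)-3,3-dimethyloxiran-2-yl]ethyl]-3-methylhex-4-ene-1,2-diol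
Product: 22 (3R)-2,2-dimethyl-3-[(3S,4E)-3-methyl-3-[(2S)-oxiran-2-yl]hex-4-en-1-yl]oxirane, via primary tosylate 21 (not isolated)
Conditions: NaH (2.2 equiv), 1-(p-toluenesulfonyl)imidazole (1.05 equiv), THF, 0 °C → rt
Reagents that add atoms: none
Why: Selective sulfonylation of the primary alkoxide followed by intramolecular Williamson closure from the hindered secondary alkoxide forms the terminal oxirane with retention at the carbinol carbon, whose C–O bond is never broken.

Step 10
Reactants: 22 (3R)-2,2-dimethyl-3-[(3S,4E)-3-methyl-3-[(2S)-oxiran-2-yl]hex-4-en-1-yl]oxirane; 23 2-methylprop-2-en-1-ol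
Product: 25 (5R,6S,7E)-6-[2-[(2R)-3,3-dimethyloxiran-2-yl]ethyl]-6-methyl-2-methylidenenon-7-ene-1,5-diol, via dilithio methallyl alkoxide 24 (not isolated)
Conditions: 23 (3 equiv), n-BuLi (6 equiv), TMEDA, Et2O, 0 °C → rt, 20 h; then 22, THF, −78 → 0 °C
Reagents that add atoms: none
Why: The allylic carbanion of the methallyl alcohol dianion opens the monosubstituted oxirane at its CH2 terminus (SN2), leaving the much more hindered trisubstituted oxirane alone and freeing the ring carbinol with its configuration intact.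

Step 11
Reactants: 25 (5R,6S,7E)-6-[2-[(2R)-3,3-dimethyloxiran-2-yl]ethyl]-6-methyl-2-methylidenenon-7-ene-1,5-diol
Product: 26 (1R,2S)-2-[2-[(2R)-3,3-dimethyloxiran-2-yl]ethyl]-4-(hydroxymethyl)-2-methylcyclohex-3-en-1-ol
Conditions: second-generation Hoveyda–Grubbs catalyst (5 mol %), CH2Cl2 (0.005 M), 40 °C
Reagents that add atoms: none
Why: Ring-closing olefin metathesis between the 1,1-disubstituted olefin and the propenyl group forms the six-membered ring with its trisubstituted double bond next to the quaternary carbon and expels propene, which carries away the spent relay carbon.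

Step 12
Reactants: 26 (1R,2S)-2-[2-[(2R)-3,3-dimethyloxiran-2-yl]ethyl]-4-(hydroxymethyl)-2-methylcyclohex-3-en-1-ol
Product: 27 (3S,4R)-3-[2-[(2R)-3,3-dimethyloxiran-2-yl]ethyl]-4-hydroxy-3-methylcyclohex-1-ene-1-carbaldehyde
Conditions: MnO2 (15 equiv), CH2Cl2, rt
Reagents that add atoms: none
Why: MnO2 oxidises only the allylic primary alcohol to the enal, the saturated secondary carbinol being inert.

Step 13
Reactants: 27 (3S,4R)-3-[2-[(2R)-3,3-dimethyloxiran-2-yl]ethyl]-4-hydroxy-3-methylcyclohex-1-ene-1-carbaldehyde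
Product: 28 (1R,2S)-2-[2-[(2R)-3,3-dimethyloxiran-2-yl]ethyl]-4-[(E)-2-iodoethenyl]-2-methylcyclohex-3-en-1-ol
Conditions: CrCl2 (8 equiv), CHI3 (3 equiv), THF/1,4-dioxane 1:6, 0 °C → rt, dark
Reagents that add atoms: iodoform IC(I)I
Why: Takai olefination converts the enal into the (E)-dienyl iodide with high E selectivity under near-neutral conditions that the free hydroxyl and the oxirane tolerate.

Step 14
Reactants: 28 (1R,2S)-2-[2-[(2R)-3,3-dimethyloxiran-2-yl]ethyl]-4-[(E)-2-iodoethenyl]-2-methylcyclohex-3-en-1-ol (2 equiv)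
Product: 30 (1R,1'R,2S,2'S)-4,4'-[(1E,3E)-buta-1,3-diene-1,4-diyl]bis{2-[2-[(2R)-3,3-dimethyloxiran-2-yl]ethyl]-2-methylcyclohex-3-en-1-ol}, via dienyl pinacol boronate 29 (not isolated)
Conditions: B2pin2 (0.5 equiv), PdCl2(dppf) (5 mol %), K3PO4 (3 equiv), 1,4-dioxane/H2O 10:1, degassed, 50 °C, dark
Reagents that add atoms: none
Why: One-pot Miyaura borylation of half of the iodide and Suzuki–Miyaura coupling with the other half joins the two sp2 carbons with retention of both olefin geometries, giving the (E,E)-tetraene directly because no protecting group remains.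

**Compound list**
1 | (S)-3-hydroxyoxolan-2-one | O[C@H]1CCOC1=O | starting material
2 | (S)-2-oxooxolan-3-yl methanesulfonate | CS(=O)(=O)O[C@H]1CCOC1=O | intermediate
3 | (3S)-1,4-dihydroxy-4-methylpentan-3-yl methanesulfonate (formed as magnesium alkoxide, freed by MeOH) | CC(C)(O)[C@@H](OS(C)(=O)=O)CCO | intermediate
4 | 2-[(2R)-3,3-dimethyloxiran-2-yl]ethan-1-ol | OCC[C@H]1OC1(C)C | intermediate
5 | (3R)-3-(2-iodoethyl)-2,2-dimethyloxirane | ICC[C@H]1OC1(C)C | intermediate
6 | (2S)-but-3-yn-2-ol | C[C@H](O)C#C | starting material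
7 | lithium (2S)-4-lithiobut-3-yn-2-olate | C[C@H](O[Li])C#C[Li] | intermediate
8 | (2S)-6-[(2R)-3,3-dimethyloxiran-2-yl]hex-3-yn-2-ol | C[C@H](O)C#CCC[C@H]1OC1(C)C | intermediate
9 | bromomagnesium (2S,3E)-3-(bromomagnesio)-6-[(2R)-3,3-dimethyloxiran-2-yl]-4-methylhex-3-en-2-olate | C[C@H](O[Mg]Br)/C([Mg]Br)=C(/C)CC[C@H]1OC1(C)C | intermediate
10 | (2S,3Z)-6-[(2R)-3,3-dimethyloxiran-2-yl]-4-methylhex-3-en-2-ol | C[C@H](O)/C=C(/C)CC[C@H]1OC1(C)C | intermediate
11 | trimethylsilyl 2-[(trimethylsilyl)oxy]acetate | C[Si](C)(C)OCC(=O)O[Si](C)(C)C | starting material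
12 | 2-[(trimethylsilyl)oxy]acetyl chloride | C[Si](C)(C)OCC(Cl)=O | intermediate
13 | (2S,3Z)-6-[(2R)-3,3-dimethyloxiran-2-yl]-4-methylhex-3-en-2-yl 2-[(trimethylsilyl)oxy]acetate | C[C@H](OC(=O)CO[Si](C)(C)C)/C=C(/C)CC[C@H]1OC1(C)C | intermediate
14 | (2S,3Z)-6-[(2R)-3,3-dimethyloxiran-2-yl]-4-methylhex-3-en-2-yl 2-hydroxyacetate | C[C@H](OC(=O)CO)/C=C(/C)CC[C@H]1OC1(C)C | intermediate
15 | dilithium O,O-cis enediolate of 14 | C[C@H](O/C(O[Li])=C/O[Li])/C=C(/C)CC[C@H]1OC1(C)C | intermediate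
16 | O,O-cis bis(trimethylsilyl) ketene acetal of 14 | C[C@H](O/C(O[Si](C)(C)C)=C/O[Si](C)(C)C)/C=C(/C)CC[C@H]1OC1(C)C | intermediate
17 | trimethylsilyl (2S,3S,4E)-3-[2-[(2R)-3,3-dimethyloxiran-2-yl]ethyl]-3-methyl-2-[(trimethylsilyl)oxy]hex-4-enoate | C/C=C/[C@](C)(CC[C@H]1OC1(C)C)[C@H](O[Si](C)(C)C)C(=O)O[Si](C)(C)C | intermediate
18 | (2S,3S,4E)-3-[2-[(2R)-3,3-dimethyloxiran-2-yl]ethyl]-2-hydroxy-3-methylhex-4-enoic acid | C/C=C/[C@](C)(CC[C@H]1OC1(C)C)[C@H](O)C(O)=O | intermediate
19 | methyl (2S,3S,4E)-3-[2-[(2R)-3,3-dimethyloxiran-2-yl]ethyl]-2-hydroxy-3-methylhex-4-enoate | C/C=C/[C@](C)(CC[C@H]1OC1(C)C)[C@H](O)C(=O)OC | intermediate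
20 | (2S,3S,4E)-3-[2-[(2R)-3,3-dimethyloxiran-2-yl]ethyl]-3-methylhex-4-ene-1,2-diol | C/C=C/[C@](C)(CC[C@H]1OC1(C)C)[C@H](O)CO | intermediate
21 | (2S,3S,4E)-3-[2-[(2R)-3,3-dimethyloxiran-2-yl]ethyl]-2-hydroxy-3-methylhex-4-en-1-yl 4-methylbenzenesulfonate | C/C=C/[C@](C)(CC[C@H]1OC1(C)C)[C@H](O)COS(=O)(=O)c1ccc(C)cc1 | intermediate
22 | (3R)-2,2-dimethyl-3-[(3S,4E)-3-methyl-3-[(2S)-oxiran-2-yl]hex-4-en-1-yl]oxirane | C/C=C/[C@](C)(CC[C@H]1OC1(C)C)[C@H]1CO1 | intermediate
23 | 2-methylprop-2-en-1-ol | OCC(C)=C | starting material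
24 | lithium 2-(lithiomethyl)prop-2-en-1-olate | [Li]CC(=C)CO[Li] | intermediate
25 | (5R,6S,7E)-6-[2-[(2R)-3,3-dimethyloxiran-2-yl]ethyl]-6-methyl-2-methylidenenon-7-ene-1,5-diol | C/C=C/[C@](C)(CC[C@H]1OC1(C)C)[C@H](O)CCC(=C)CO | intermediate
26 | (1R,2S)-2-[2-[(2R)-3,3-dimethyloxiran-2-yl]ethyl]-4-(hydroxymethyl)-2-methylcyclohex-3-en-1-ol | OCC1=C[C@](C)(CC[C@H]2OC2(C)C)[C@H](O)CC1 | intermediate
27 | (3S,4R)-3-[2-[(2R)-3,3-dimethyloxiran-2-yl]ethyl]-4-hydroxy-3-methylcyclohex-1-ene-1-carbaldehyde | O=CC1=C[C@](C)(CC[C@H]2OC2(C)C)[C@H](O)CC1 | intermediate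
28 | (1R,2S)-2-[2-[(2R)-3,3-dimethyloxiran-2-yl]ethyl]-4-[(E)-2-iodoethenyl]-2-methylcyclohex-3-en-1-ol | I/C=C/C1=C[C@](C)(CC[C@H]2OC2(C)C)[C@H](O)CC1 | intermediate
29 | (1R,2S)-2-[2-[(2R)-3,3-dimethyloxiran-2-yl]ethyl]-2-methyl-4-[(E)-2-(4,4,5,5-tetramethyl-1,3,2-dioxaborolan-2-yl)ethenyl]cyclohex-3-en-1-ol | CC1(C)OB(/C=C/C2=C[C@](C)(CC[C@H]3OC3(C)C)[C@H](O)CC2)OC1(C)C | intermediate
30 | (1R,1'R,2S,2'S)-4,4'-[(1E,3E)-buta-1,3-diene-1,4-diyl]bis{2-[2-[(2R)-3,3-dimethyloxiran-2-yl]ethyl]-2-methylcyclohex-3-en-1-ol} (CNP0229121.4) | CC1(C)O[C@@H]1CC[C@@]1(C)C=C(/C=C/C=C/C2=C[C@](C)(CC[C@H]3OC3(C)C)[C@H](O)CC2)CC[C@H]1O | target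

**Count and risks**
Total steps: 14. Longest linear sequence: 14 steps (1 → 30); 6, 11 and 23 enter as bought building blocks.

Most likely to fail, first: step 2. The α-mesyloxy lactone may enolise, racemise or suffer bromide displacement before the second Grignard addition. The fallback sets out from 1 and comes back at 4. Excess MeMgBr opens 1 to (3S)-4-methylpentane-1,3,4-triol F1. TBSCl/imidazole at 0 °C silylates only the primary hydroxyl to give (3S)-1-[(tert-butyldimethylsilyl)oxy]-4-methylpentane-3,4-diol F2. MsCl/Et3N sulfonylates the secondary hydroxyl to give (3S)-1-[(tert-butyldimethylsilyl)oxy]-4-hydroxy-4-methylpentan-3-yl methanesulfonate F3. K2CO3/MeOH closes the oxirane with inversion to tert-butyl{2-[(2R)-3,3-dimethyloxiran-2-yl]ethoxy}dimethylsilane F4, and Bu4NF releases 4. Masking the primary oxygen is needed because a primary leaving group would let the tertiary alkoxide close a tetrahydrofuran instead.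

Second: step 5. The oxirane may not survive several equivalents of MeMgBr with the iron catalyst. The fallback sets out from 6 (with iodide 5) and comes back at 10, replacing steps 4 and 5. n-BuLi (2 equiv) then MeI gives (2S)-pent-3-yn-2-ol F5. NaAlH2(OCH2CH2OMe)2 then I2 gives (2S,3Z)-4-iodopent-3-en-2-ol F6 by trans-hydroalumination, with iodine cis to the carbinol carbon. Zinc insertion into 5 (Zn dust, LiCl, THF, 25 °C) gives {2-[(2R)-3,3-dimethyloxiran-2-yl]ethyl}zinc iodide F7. Negishi coupling of F7 with F6 (Pd(OAc)2, SPhos, THF, rt) proceeds with retention of olefin geometry and puts the chain cis to the carbinol carbon, giving 10.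

Third: step 10. The dianion may give low conversion with the hindered terminal oxirane or attack the second oxirane. The fallback sets out from 22 and comes back at 27, replacing steps 10 to 12 and closing the ring by aldol condensation instead of metathesis. But-3-enylmagnesium bromide with catalytic CuI (THF, −30 °C) opens the terminal oxirane to (6R,7S,8E)-7-[2-[(2R)-3,3-dimethyloxiran-2-yl]ethyl]-7-methyldeca-1,8-dien-6-ol F8. Ozonolysis (O3, CH2Cl2/MeOH, −78 °C; Me2S) cleaves both olefins to (2R,3R)-2-[2-[(2R)-3,3-dimethyloxiran-2-yl]ethyl]-3-hydroxy-2-methylheptanedial F9, which rests as its lactol. Piperidinium acetate in toluene then effects an intramolecular aldol condensation in which only the distal aldehyde can enolise and the neopentyl aldehyde acts as acceptor, giving enal 27.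

Further compounds
F1 | step 2 | (3S)-4-methylpentane-1,3,4-triol | CC(C)(O)[C@@H](O)CCO
F2 | step 2 | (3S)-1-[(tert-butyldimethylsilyl)oxy]-4-methylpentane-3,4-diol | CC(C)(O)[C@@H](O)CCO[Si](C)(C)C(C)(C)C
F3 | step 2 | (3S)-1-[(tert-butyldimethylsilyl)oxy]-4-hydroxy-4-methylpentan-3-yl methanesulfonate | CC(C)(O)[C@@H](OS(C)(=O)=O)CCO[Si](C)(C)C(C)(C)C
F4 | step 2 | tert-butyl{2-[(2R)-3,3-dimethyloxiran-2-yl]ethoxy}dimethylsilane | CC(C)(C)[Si](C)(C)OCC[C@H]1OC1(C)C
F5 | step 5 | (2S)-pent-3-yn-2-ol | C[C@H](O)C#CC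
F6 | step 5 | (2S,3Z)-4-iodopent-3-en-2-ol | C[C@H](O)/C=C(/C)I
F7 | step 5 | {2-[(2R)-3,3-dimethyloxiran-2-yl]ethyl}zinc iodide | I[Zn]CC[C@H]1OC1(C)C
F8 | step 10 | (6R,7S,8E)-7-[2-[(2R)-3,3-dimethyloxiran-2-yl]ethyl]-7-methyldeca-1,8-dien-6-ol | C/C=C/[C@](C)(CC[C@H]1OC1(C)C)[C@H](O)CCCC=C
F9 | step 10 | (2R,3R)-2-[2-[(2R)-3,3-dimethyloxiran-2-yl]ethyl]-3-hydroxy-2-methylheptanedial | O=C[C@](C)(CC[C@H]1OC1(C)C)[C@H](O)CCCC=O
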